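## Structural features

The target is a C15 tricycle with two (Z)-2-methylbut-2-enoate (angelate) esters and one free hydroxyl; atoms are numbered C1 (ketone), C2=C3 (enone alkene, methyl on C3), C4 and C11 (bridgehead CH, C11 next to C1), C5 (cyclobutane CH), C6 (gem-dimethyl), C7 and C8 (acyloxy carbons), C9 (carbinol) and C10 (quaternary, methyl). Ring B is the cyclobutane C4–C5–C11–C10; it is bridged on one face by C1–C2–C3, which makes the cyclohexenone ring A (a bicyclo[3.1.1]hept-3-en-2-one), and on the other face by C6–C7–C8–C9, which joins C5 to C10 and closes the seven-membered ring C. Seven stereocentres are contiguous: C4, C5, C11 and C10 on ring B (C5–H and the C10 methyl on the enone side, C6 and C9 on the far side), then C9, C8 and C7 on ring C, with O7 trans to O8 and O8 cis to O9. Fragile are the angelates (Z to E isomerisation, migration onto the cis 9-hydroxyl, attack by hydride or strong base), the strained cyclobutane when a radical, cation or carbonyl sits beside it, and the enone. The real difficulty is twofold: ring B with a quaternary C10 wedged between C9 and C11 and a tert-alkyl group on C5, and telling three secondary hydroxyls apart, two of which (O7, O9) are neopentyl. The key step uses the fact that the C10–C11 bond of ring B lies between two oxygen-bearing carbons: C9 can be a nitrile that stabilises a carbanion on C10, and C11–C1 can be an epoxide that C10 opens at C11 while the oxygen stays on C1, where the ketone is needed.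

## Logic of the disconnections

28 ⇒ 27 + 25; 27 ⇒ 26; 26 ⇒ 23 + 25. Bonds cut: O8–acyl, then O7–acyl. The esters are the most fragile groups and go on last, one at a time, so that O9 never has to compete with O7: in 23 the cis O8/O9 pair is tied as an acetonide and only O7 is free; in 27 only O8 and O9 are free. Gain: the problem shrinks to 23 and one acyl donor. Demand: the last acylation must choose the ordinary secondary O8 over the neopentyl O9, and neither acylation may isomerise the Z alkene.

25 ⇒ 24. Bond cut: the anhydride C–O bond between the angeloyl and the aroyl group. The acyl donor is made once, apart from the substrate, so both acylations draw on one defined species and the substrate never meets an acid chloride. Gain: 24 is bought. Demand: activation must leave the Z alkene untouched, and the donor must deliver the angeloyl and not the aroyl group.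

23 ⇒ 22 ⇒ 20 ⇒ 19. No skeletal bond is cut; the free O7, the C2=C3 π bond and the C1 carbonyl are traced back to a benzylic ether, a saturated ring and a C1 carbinol. The enone is made before any ester is present, so strong base and palladium never meet an angelate, and while O8/O9 are masked, so C1 is the only hydroxyl to oxidise. Gain: 19 has no sp2 carbon in the core. Demand: 20 must enolise towards C2 only, and hydride loss must come from C3.

19 ⇒ 18 ⇒ 17. Bond cut: C8–C9 (ring C), a reductive coupling of two aldehydes. It falls between two carbinol carbons that ring B holds on the same face. Gain: ring C and two stereocentres disappear. Demand: a cis diol, trans to the protected O7, formed faster than the C9 ketyl can open the cyclobutane.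

17 ⇒ 16 ⇒ 15 ⇒ 13. No skeletal bond is cut; the two aldehydes go back to the nitrile (C9) and an acetal-protected carbinol (C8). The acetonide of 13 cannot tell O7 from O8, and a free O7 would add to the C9 aldehyde as a six-membered lactol, so it is exchanged for an arylidene acetal that one hydride reagent opens to an O7 ether while it reduces the nitrile. Demand: opening at O8 only, and oxidation of the primary carbinol beside a free C1 hydroxyl.

13 ⇒ 12. Bond cut: C10–C11 (ring B). The cut uses the two flanking oxygens, removes the cyclobutane and two stereocentres and leaves a monocyclic cyclohexene oxide. Demand: attack at C11 and not C1, from the face opposite the oxirane, with the nitrile turned towards the C5 group.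

12 ⇒ 11 ⇒ 9 + 10. Bonds cut: the two oxirane C–O bonds, then C9–C10. Gain: an ordinary methyl ketone. Demand: epoxidation trans to the C4 and C5 substituents; the C4 centre next to the ketone must survive the basic cyanation.

9 ⇒ 7 + 8. Bonds cut: C4–C5 and C2–C3. The cyclohexene retron with acetyl on C4 is a Diels–Alder adduct. Gain: two partners without ring stereocentres. Demand: "ortho" orientation, endo approach (C4/C5 cis) and catalyst control of the ring centres relative to the remote C7.

7 ⇒ 5 ⇒ 4. Bonds cut: C11–C1 (alkenyl–alkenyl coupling) and the C5≡C11 unit back to the aldehyde carbon C5. Demand: E geometry at C5=C11.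

4 ⇒ 3 ⇒ 2 ⇒ 1. No skeletal bond is cut; C5–C8 with the C7 stereocentre are taken intact from 1 (lactone carbonyl carbon = C8, lactone CH2 = C5). Demand: the acetonide must form on the 1,2-diol.

## Other disconnections considered

Alternative 1: The cut removes two bonds of ring B at once, C5–C11 and C4–C10, and leads to the open-chain dienoyl chloride A1, in which C1 already carries a silyloxy group and C9 is a protected CH2O unit. Forward, Et3N would dehydrochlorinate A1 through the C3 methyl group, and the ketene function so formed would add across the E C11=C10 alkene in a crossed [2+2] reaction, giving cyclobutanone A2 with ring A closed in the same step.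
- In favour: two rings, two C–C bonds and the quaternary C10 arise in one step from an acyclic precursor. The alkene geometry is carried into C10, and the usual polarity of ketene additions (carbonyl carbon to the less substituted C11) matches the crossed orientation.
- Against: C5 emerges as a carbonyl carbon, so the quaternary C6 would have to be added to a hindered, strained cyclobutanone and the tertiary oxygen removed with control of C5, before C7 and C8 exist. The single C1 centre would be the only source of absolute configuration.
- Comparison: in bonds and rings per step this plan is better than the chosen one (step 9 forms one bond and one ring). Mechanistically the two key steps are about equally well founded. In step economy it falls behind, because 13 already holds C5–C8 with C7 set, whereas A2 lacks C6–C8 and a practical way to attach them.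

Alternative 2: The cut is made at the C2=C3 alkene, traced back to a sulfonyl group bridging C2 and C3 in the seven-membered cyclic sulfone A3, whose frame already contains rings B and C, an 8,9-acetonide and a 7-silyl ether. Forward, KOH on Al2O3 with CBr2F2 would halogenate A3 next to sulfur, close the three-membered ring from the other α-carbon and extrude the sulfonyl bridge (Ramberg–Bäcklund reaction), contracting the heterocycle to ring A and giving alkene A4; allylic oxidation at C1 would follow.
- In favour: the alkene is placed without ambiguity under conditions that acetals and silyl ethers tolerate. The finish by allylic oxidation of a pinene-type alkene spares the ketone dehydrogenation of step 16; on this point the alternative is the equal of the chosen plan or slightly better.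
- Against: the key step creates no stereocentre and no bond of the strained core. Ring B, the quaternary C10 and ring C must all be present in A3, so the hard problems are only moved into the synthesis of a bridged sulfur heterocycle.
- Comparison: structurally it simplifies far less than the C10–C11 cut. Mechanistically it is reliable. In step count it would be longer, since sulfur must be brought in and removed in addition to everything the chosen plan needs.

Alternative 3: The cut follows a retro 1,2-shift that moves C10 from C11 back to C1 and then opens the resulting norbornene at C1–C11 and C4–C5, giving the silyloxycyclopentadiene A5 (C1–C4 and C10) and the nitroalkene A6 (C5, C11 and the C6–C8 chain, available from 4). Forward, an endo Diels–Alder reaction of A5 with A6 would give norbornene A7 (silyloxy on bridgehead C1, nitro endo on C11, chain exo on C5); a later ionisation at C11 with migration of C10 and carbonyl formation at C1 would reshape the skeleton.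
- In favour: two C–C bonds and four stereocentres, the quaternary C10 among them, in one step. C1 and C2=C3 are already at the oxidation level of the target, so the enone would emerge from the shift itself; here the alternative is better than the chosen plan.
- Against: A5 has its own stereocentre at C10, would have to be made as one enantiomer and would have to react on the face syn to the nitrile. The shift must run from the norbornane to the more strained bicyclo[3.1.1] frame with a nitro group as leaving group, against easier elimination or cycloreversion.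
- Comparison: structurally more convergent and potentially shorter. Mechanistically much less secure than the SN2 opening of 12, whose trajectory and leaving group are well defined. Ring C would be closed in the same way in both plans, so that part is equal.

Key step: step 9

Assumption (step 6): the boron cation built on (R)-diphenylprolinol is taken to expose the Cα-Re face of 8, as its binding model for enones suggests; if the sense is the opposite, the enantiomeric catalyst is used and nothing else changes.
Remark: C10 in 11 and 12 and the acetal carbon in 15 arise as epimer mixtures that converge in steps 9 and 11; the SMILES of 11 and 12 show one C10 epimer.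

## Route

Step 1
Reactants: 1 (S)-pantolactone
Product: 2 (2S)-3,3-dimethylbutane-1,2,4-triol
Conditions: LiAlH4, THF, 0 °C to reflux; NaOH/H2O work-up
Reagents that add atoms: none
Why: Hydride reduction of the lactone (carbonyl carbon becomes the C8 carbinol, ring CH2O the C5 carbinol); no bond to the C7 stereocentre is touched.

Step 2
Reactants: 2 (2S)-3,3-dimethylbutane-1,2,4-triol
Product: 3 2-[(4S)-2,2-dimethyl-1,3-dioxolan-4-yl]-2-methylpropan-1-ol
Conditions: Me2C(OMe)2, acetone, TsOH·H2O (cat.), rt
Reagents that add atoms: 2,2-dimethoxypropane, COC(C)(C)OC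
Why: Thermodynamic acetonide formation prefers the five-membered 1,2-dioxolane (O7/O8) over the 1,3-dioxane with its axial methyl, leaving the neopentyl C5 carbinol free.

Step 3
Reactants: 3 2-[(4S)-2,2-dimethyl-1,3-dioxolan-4-yl]-2-methylpropan-1-ol
Product: 4 2-[(4S)-2,2-dimethyl-1,3-dioxolan-4-yl]-2-methylpropanal
Conditions: (COCl)2, DMSO, CH2Cl2, −78 °C; Et3N, to 0 °C
Reagents that add atoms: none
Why: Swern oxidation; the aldehyde (C5) has no α-hydrogen, so it can neither enolise nor epimerise.

Step 4
Reactants: 4 2-[(4S)-2,2-dimethyl-1,3-dioxolan-4-yl]-2-methylpropanal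
Product: 5 (4S)-2,2-dimethyl-4-(2-methylbut-3-yn-2-yl)-1,3-dioxolane
Conditions: MeC(O)C(N2)P(O)(OMe)2, K2CO3, MeOH, 0 °C to rt
Reagents that add atoms: dimethyl (1-diazo-2-oxopropyl)phosphonate, CC(=O)C(=[N+]=[N-])P(=O)(OC)OC
Why: Seyferth–Gilbert homologation under Ohira–Bestmann conditions: the diazomethylphosphonate anion made in situ adds to the aldehyde, phosphate is lost and the alkylidene carbene rearranges to the terminal alkyne; the new carbon is C11.

Step 5
Reactants: 5 (4S)-2,2-dimethyl-4-(2-methylbut-3-yn-2-yl)-1,3-dioxolane
Product: 7 (4S)-2,2-dimethyl-4-[(3E)-2-methylhexa-3,5-dien-2-yl]-1,3-dioxolane, via alkenylzirconocene chloride 6 (not isolated)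
Conditions: Cp2Zr(H)Cl, THF, rt; then CH2=CHBr, Pd(PPh3)4 (5 mol %), rt
Reagents that add atoms: vinyl bromide, C=CBr
Why: Syn hydrozirconation puts zirconium on the terminal carbon (E alkenyl metal), and the palladium-catalysed Negishi-type coupling with vinyl bromide proceeds with retention, so the C5=C11 alkene is E and the diene can reach the s-cis form.

Step 6
Reactants: 7 (4S)-2,2-dimethyl-4-[(3E)-2-methylhexa-3,5-dien-2-yl]-1,3-dioxolane; 8 (E)-pent-3-en-2-one
Product: 9 1-[(1S,2R,6R)-2-{2-[(4S)-2,2-dimethyl-1,3-dioxolan-4-yl]propan-2-yl}-6-methylcyclohex-3-en-1-yl]ethan-1-one (acetyl on C4 cis to the C5 chain, trans to the C3 methyl)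
Conditions: N-protonated (R)-3,3-diphenyl-1-(2-methylphenyl)tetrahydro-1H,3H-pyrrolo[1,2-c][1,3,2]oxazaborole bis(trifluoromethanesulfonyl)imide (20 mol %), CH2Cl2, −40 to −20 °C
Reagents that add atoms: none
Why: Lewis-acid-catalysed Diels–Alder reaction: the unsubstituted diene terminus C2 (largest HOMO coefficient) bonds to the enone β-carbon C3, so the acetyl-bearing C4 ends next to C5. Endo approach of the boron-bound acetyl puts it cis to the C5 chain, the E enone keeps the C3 methyl trans to acetyl, and the chiral boron cation selects the enone face, which fixes C3, C4 and C5 relative to the remote C7.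

Step 7
Reactants: 9 cyclohexenyl methyl ketone (as named in step 6); 10 tosylmethyl isocyanide (TosMIC)
Product: 11 2-[(1S,2R,6R)-2-{2-[(4S)-2,2-dimethyl-1,3-dioxolan-4-yl]propan-2-yl}-6-methylcyclohex-3-en-1-yl]propanenitrile (both C10 epimers)
Conditions: t-BuOK, DME/t-BuOH, 0 °C to rt
Reagents that add atoms: none
Why: Van Leusen reductive cyanation: the TosMIC anion adds to the ketone, the oxazoline opens, and loss of formate and sulfinate leaves the nitrile with C9 as its carbon. C10 forms as both epimers, which is immaterial because step 9 deprotonates it; C4 keeps its configuration provided addition outruns enolisation.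

Step 8
Reactants: 11 cyclohexenyl nitrile (as named in step 7)
Product: 12 2-[2-{2-[(4S)-2,2-dimethyl-1,3-dioxolan-4-yl]propan-2-yl}-4-methyl-7-oxabicyclo[4.1.0]heptan-3-yl]propanenitrile (oxirane at C11–C1, trans to the C4 and C5 substituents, cis to the C3 methyl)
Conditions: mCPBA, NaHCO3, CH2Cl2, 0 °C
Reagents that add atoms: 3-chloroperoxybenzoic acid, OOC(=O)c1cccc(Cl)c1
Why: Prilezhaev epoxidation: the peracid approaches the ring alkene from the face opposite the allylic tert-alkyl group on C5 and the C4 chain, so the oxirane is trans to both, as the backside trajectory of step 9 requires.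

Step 9
Reactants: 12 epoxy nitrile (as named in step 8)
Product: 13 2-hydroxy-4,6-dimethyl-7-{2-[(4S)-2,2-dimethyl-1,3-dioxolan-4-yl]propan-2-yl}bicyclo[3.1.1]heptane-6-carbonitrile (C10 methyl over the C1–C2–C3 bridge, nitrile and the C5 chain on the far face, C1–OH and C3 methyl on the side of the C5 bridge)
Conditions: KN(SiMe3)2 (1.5 equiv), toluene, 0 °C to rt (to 60 °C if slow); H2O
Reagents that add atoms: none
Why: KN(SiMe3)2 reversibly removes the proton α to the nitrile, and the planar C10 keteniminate opens the epoxide at C11 in an intramolecular SN2 reaction, collinear with and anti to the C11–O bond. The closest known reaction type is the epoxynitrile cyclisation to cyclobutanols, in which the exo mode is preferred; the bridging across a six-membered ring parallels the enolate alkylations that build the pinane skeleton. The ring closed is the cyclobutane C4–C5–C11–C10, by a 4-exo-tet closure (the C11–O bond broken lies outside the new ring), which turns the cyclohexane into a bicyclo[3.1.1]heptane. C11 is set by inversion: the oxirane oxygen is trans to the C4 chain, so C10 enters on the face that the chain occupies and the oxygen stays on C1 with retention. C10 is set by the size difference of its substituents: the slim nitrile takes the position facing the C5 tert-alkyl group and the methyl the position over C1–C2–C3. The selectivity needed is attack at C11 and not at C1 (which would give a bicyclo[2.2.1]heptane): the large C5 group sits pseudo-equatorial and so holds the cis C4 chain axial, 1,3-syn to the trans-diaxial (Fürst–Plattner) trajectory at C11, while C1 could be reached only through a boat. Nitrile deprotonation must also outrun base-induced isomerisation of the epoxide to an allylic alcohol, which the non-nucleophilic amide base in toluene favours.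

Step 10
Reactants: 13 bicyclic hydroxy nitrile acetonide (as named in step 9)
Product: 15 4-methoxybenzylidene acetal of the O7/O8 diol of 13 (C1–OH free, both acetal epimers), via triol nitrile 14 (not isolated)
Conditions: CSA (cat.), MeOH, rt; evaporate; 4-MeOC6H4CH(OMe)2, CSA (cat.), CH2Cl2, rt
Reagents that add atoms: 4-methoxybenzaldehyde dimethyl acetal, COc1ccc(cc1)C(OC)OC
Why: Acid-catalysed acetal exchange: methanolysis removes the acetonide, and only the 1,2-diol can form a cyclic acetal with the aryl aldehyde acetal (C1–OH stays free). The new acetal carbon is an epimer mixture that is erased in step 11.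

Step 11
Reactants: 15 arylidene acetal nitrile (as named in step 10)
Product: 16 bicyclic hydroxy aldehyde: C9 aldehyde on C10, side chain C(CH3)2–CH(O-4-methoxybenzyl)–CH2OH, C1–OH free
Conditions: i-Bu2AlH (6 equiv), CH2Cl2, −78 to 0 °C; aq. potassium sodium tartrate, then wet SiO2
Reagents that add atoms: water, O
Why: DIBAL does two jobs: it reduces the nitrile to the N-aluminio aldimine (aldehyde C9 after hydrolysis) and, by binding the less hindered primary O8, cleaves the arylidene acetal regioselectively, leaving O7 as its 4-methoxybenzyl ether and C8 as the free carbinol.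

Step 12
Reactants: 16 hydroxy aldehyde (as named in step 11)
Product: 17 dialdehyde: C8 and C9 aldehydes, 7-O-(4-methoxybenzyl), C1–OH free
Conditions: PhI(OAc)2, TEMPO (10 mol %), CH2Cl2, rt
Reagents that add atoms: none
Why: Oxoammonium (TEMPO) oxidation with PhI(OAc)2 as terminal oxidant is strongly selective for the primary carbinol C8 over the hindered secondary C1–OH and does not over-oxidise; no base is present, so the α-alkoxy centre C7 should keep its configuration.

Step 13
Reactants: 17 dialdehyde (as named in step 12)
Product: 18 tricyclic triol: ring C closed at C8–C9; 8-OH cis to 9-OH and trans to the 7-O-(4-methoxybenzyl) group; C1–OH as in 13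
Conditions: SmI2 (3 equiv), t-BuOH, THF, −78 °C to rt
Reagents that add atoms: none
Why: Pinacol coupling with divalent samarium: the two aldehydes, held on the same face of ring B, are reduced to ketyls that couple through a samarium-bridged arrangement, which gives the cis 8,9-diol. The C8 oxygen turns away from the adjacent 7-alkoxy group, so O8 is trans to O7; at −78 °C the coupling should outrun opening of the cyclobutane from the C9 ketyl.

Step 14
Reactants: 18 tricyclic triol (as named in step 13)
Product: 19 8,9-O-isopropylidene derivative of 18 (C1–OH free, 7-O-(4-methoxybenzyl))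
Conditions: Me2C(OMe)2, PPTS (cat.), acetone, rt
Reagents that add atoms: 2,2-dimethoxypropane, COC(C)(C)OC
Why: Only the cis 8,9-diol can form a five-membered acetonide, which masks O8 and O9 together and so sets them apart from O7 and from the C1 hydroxyl.

Step 15
Reactants: 19 acetonide alcohol (as named in step 14)
Product: 20 C1 ketone of 19
Conditions: Dess–Martin periodinane, NaHCO3, CH2Cl2, rt
Reagents that add atoms: none
Why: Dess–Martin oxidation of the only free hydroxyl gives the C1 ketone under buffered conditions; the one α-stereocentre, bridgehead C11, cannot enolise and so cannot epimerise.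

Step 16
Reactants: 20 tricyclic ketone (as named in step 15)
Product: 22 C2=C3 enone (8,9-acetonide, 7-O-(4-methoxybenzyl)), via trimethylsilyl enol ether 21 (not isolated)
Conditions: LDA, Me3SiCl, THF, −78 °C; then Pd(OAc)2 (1.1 equiv), MeCN, rt
Reagents that add atoms: none
Why: Saegusa–Ito dehydrogenation: the ketone can enolise only towards C2 because C11 is a bridgehead, the silyl enol ether passes its enolate to divalent palladium, and β-hydride elimination from C3 gives the enone. The C3 stereocentre is removed here on purpose.

Step 17
Reactants: 22 enone 4-methoxybenzyl ether (as named in step 16)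
Product: 23 7-hydroxy enone with 8,9-acetonide
Conditions: DDQ, CH2Cl2/pH 7 buffer, 0 °C to rt
Reagents that add atoms: none
Why: Oxidative cleavage of the 4-methoxybenzyl ether by DDQ (benzylic hydride abstraction, hydrolysis of the hemiacetal) frees O7 alone; acetonide and enone are inert.

Step 18
Reactants: 24 angelic acid, (Z)-2-methylbut-2-enoic acid
Product: 25 (Z)-2-methylbut-2-enoic 2,4,6-trichlorobenzoic anhydride (mixed anhydride, toluene solution)
Conditions: 2,4,6-Cl3C6H2COCl (1.0 equiv), Et3N (1.05 equiv), toluene, 0 °C to rt; filter off Et3N·HCl under argon; filtrate kept at −20 °C and drawn on in steps 19 and 21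
Reagents that add atoms: 2,4,6-trichlorobenzoyl chloride, O=C(Cl)c1c(Cl)cc(Cl)cc1Cl
Why: Acyl substitution of the aroyl chloride by the triethylammonium carboxylate (the activation stage of the Yamaguchi esterification) gives the mixed anhydride; no nucleophilic catalyst or conjugate addition is involved, so the Z geometry of 24 should be kept.

Step 19
Reactants: 23 7-hydroxy enone acetonide (as named in step 17); 25 mixed anhydride (as named in step 18)
Product: 26 7-O-angeloyl enone with 8,9-acetonide
Conditions: 25 (3 equiv), Et3N (3 equiv), toluene, 80 °C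
Reagents that add atoms: none
Why: Yamaguchi-type acylation with the preformed mixed anhydride: the neopentyl 7-OH, the one free hydroxyl, attacks the angeloyl carbonyl because the aroyl carbonyl is screened by its two ortho chlorines; working without a nucleophilic acyl-transfer catalyst is the usual way to avoid Z to E isomerisation to the tiglate.

Step 20
Reactants: 26 7-angelate acetonide (as named in step 19)
Product: 27 7-O-angeloyl-8,9-dihydroxy enone
Conditions: AcOH/H2O 4:1, 40 °C
Reagents that add atoms: none
Why: Mild aqueous acid hydrolyses the cis acetonide; ester, enone and cyclobutane tolerate it, and no base is present to move the 7-acyl group.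

Step 21
Reactants: 27 7-angelate diol (as named in step 20); 25 mixed anhydride (as named in step 18)
Product: 28 CNP0256888.1, the 7,8-di-O-angeloyl-9-hydroxy enone
Conditions: 25 (1.5 equiv), Et3N (1.5 equiv), toluene, 60 °C
Reagents that add atoms: none
Why: Same acylation with a small excess of the anhydride: O8 is a secondary hydroxyl between two CH carbons, whereas O9 is neopentyl (next to quaternary C10) and shielded by ring B, so mono-acylation should occur at O8 and complete the target.

## Compound list

1 | (S)-pantolactone, (3S)-3-hydroxy-4,4-dimethyloxolan-2-one | CC1(C)COC(=O)[C@H]1O | starting material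
2 | (2S)-3,3-dimethylbutane-1,2,4-triol | OC[C@@H](O)C(C)(C)CO | intermediate
3 | 2-[(4S)-2,2-dimethyl-1,3-dioxolan-4-yl]-2-methylpropan-1-ol | CC1(C)OC[C@@H](O1)C(C)(C)CO | intermediate
4 | 2-[(4S)-2,2-dimethyl-1,3-dioxolan-4-yl]-2-methylpropanal | CC1(C)OC[C@@H](O1)C(C)(C)C=O | intermediate
5 | (4S)-2,2-dimethyl-4-(2-methylbut-3-yn-2-yl)-1,3-dioxolane | CC1(C)OC[C@@H](O1)C(C)(C)C#C | intermediate
6 | (E)-alkenylzirconocene chloride from 5 (Cp2ZrCl on the terminal carbon) | CC1(C)OC[C@@H](O1)C(C)(C)/C=C/[Zr](Cl)(C2C=CC=C2)C2C=CC=C2 | intermediate (not isolated)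
7 | (4S)-2,2-dimethyl-4-[(3E)-2-methylhexa-3,5-dien-2-yl]-1,3-dioxolane | CC1(C)OC[C@@H](O1)C(C)(C)/C=C/C=C | intermediate
8 | (E)-pent-3-en-2-one | C/C=C/C(C)=O | starting material
9 | 1-[(1S,2R,6R)-2-{2-[(4S)-2,2-dimethyl-1,3-dioxolan-4-yl]propan-2-yl}-6-methylcyclohex-3-en-1-yl]ethan-1-one | CC1(C)OC[C@@H](O1)C(C)(C)[C@@H]2C=CC[C@@H](C)[C@@H]2C(C)=O | intermediate
10 | tosylmethyl isocyanide (TosMIC) | Cc1ccc(cc1)S(=O)(=O)C[N+]#[C-] | starting material
11 | 2-[(1S,2R,6R)-2-{2-[(4S)-2,2-dimethyl-1,3-dioxolan-4-yl]propan-2-yl}-6-methylcyclohex-3-en-1-yl]propanenitrile (C10 epimers, one written) | CC1(C)OC[C@@H](O1)C(C)(C)[C@@H]2C=CC[C@@H](C)[C@@H]2[C@@H](C)C#N | intermediate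
12 | epoxy nitrile, oxirane trans to the C4 and C5 substituents (key-step precursor; C10 epimers, one written) | CC1(C)OC[C@@H](O1)C(C)(C)[C@@H]2[C@H]3O[C@H]3C[C@@H](C)[C@@H]2[C@@H](C)C#N | intermediate
13 | 2-hydroxy-4,6-dimethyl-7-{2-[(4S)-2,2-dimethyl-1,3-dioxolan-4-yl]propan-2-yl}bicyclo[3.1.1]heptane-6-carbonitrile (key-step product) | CC1(C)OC[C@@H](O1)C(C)(C)[C@@H]2[C@H]3[C@@H](O)C[C@@H](C)[C@@H]2[C@@]3(C)C#N | intermediate
14 | triol nitrile (13 without the acetonide) | OC[C@@H](O)C(C)(C)[C@@H]2[C@H]3[C@@H](O)C[C@@H](C)[C@@H]2[C@@]3(C)C#N | intermediate (not isolated)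
15 | O7/O8 4-methoxybenzylidene acetal of 14 (acetal epimers) | COc1ccc(cc1)C4OC[C@@H](O4)C(C)(C)[C@@H]2[C@H]3[C@@H](O)C[C@@H](C)[C@@H]2[C@@]3(C)C#N | intermediate
16 | bicyclic C9 aldehyde with 7-O-(4-methoxybenzyl), C8 carbinol and C1–OH | OC[C@@H](OCc1ccc(OC)cc1)C(C)(C)[C@@H]2[C@H]3[C@@H](O)C[C@@H](C)[C@@H]2[C@@]3(C)C=O | intermediate
17 | C8,C9 dialdehyde with 7-O-(4-methoxybenzyl) and C1–OH | O=C[C@@H](OCc1ccc(OC)cc1)C(C)(C)[C@@H]2[C@H]3[C@@H](O)C[C@@H](C)[C@@H]2[C@@]3(C)C=O | intermediate
18 | tricyclic 1,8,9-triol, 7-O-(4-methoxybenzyl); 8,9-cis, 7,8-trans | O[C@@H]1[C@@H](OCc4ccc(OC)cc4)C(C)(C)[C@@H]2[C@H]3[C@@H](O)C[C@@H](C)[C@@H]2[C@@]3(C)[C@@H]1O | intermediate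
19 | 8,9-O-isopropylidene derivative of 18 | CC4(C)O[C@@H]1[C@@H](OCc5ccc(OC)cc5)C(C)(C)[C@@H]2[C@H]3[C@@H](O)C[C@@H](C)[C@@H]2[C@@]3(C)[C@@H]1O4 | intermediate
20 | C1 ketone of 19 | CC4(C)O[C@@H]1[C@@H](OCc5ccc(OC)cc5)C(C)(C)[C@@H]2[C@H]3C(=O)C[C@@H](C)[C@@H]2[C@@]3(C)[C@@H]1O4 | intermediate
21 | trimethylsilyl enol ether (C1=C2) of 20 | CC4(C)O[C@@H]1[C@@H](OCc5ccc(OC)cc5)C(C)(C)[C@@H]2[C@H]3C(O[Si](C)(C)C)=C[C@@H](C)[C@@H]2[C@@]3(C)[C@@H]1O4 | intermediate (not isolated)
22 | C2=C3 enone, 8,9-acetonide, 7-O-(4-methoxybenzyl) | CC4(C)O[C@@H]1[C@@H](OCc5ccc(OC)cc5)C(C)(C)[C@@H]2[C@H]3C(=O)C=C(C)[C@@H]2[C@@]3(C)[C@@H]1O4 | intermediate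
23 | 7-hydroxy enone, 8,9-acetonide | CC4(C)O[C@@H]1[C@@H](O)C(C)(C)[C@@H]2[C@H]3C(=O)C=C(C)[C@@H]2[C@@]3(C)[C@@H]1O4 | intermediate
24 | angelic acid, (Z)-2-methylbut-2-enoic acid | C/C=C(/C)C(=O)O | starting material
25 | (Z)-2-methylbut-2-enoic 2,4,6-trichlorobenzoic anhydride | C/C=C(/C)C(=O)OC(=O)c1c(Cl)cc(Cl)cc1Cl | intermediate
26 | 7-O-angeloyl enone, 8,9-acetonide | CC4(C)O[C@@H]1[C@@H](OC(=O)/C(C)=C\C)C(C)(C)[C@@H]2[C@H]3C(=O)C=C(C)[C@@H]2[C@@]3(C)[C@@H]1O4 | intermediate
27 | 7-O-angeloyl-8,9-dihydroxy enone | O[C@@H]1[C@@H](OC(=O)/C(C)=C\C)C(C)(C)[C@@H]2[C@H]3C(=O)C=C(C)[C@@H]2[C@@]3(C)[C@@H]1O | intermediate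
28 | CNP0256888.1, 7,8-di-O-angeloyl-9-hydroxy enone | C/C=C(/C)C(=O)O[C@@H]1[C@@H](OC(=O)/C(C)=C\C)C(C)(C)[C@@H]2[C@H]3C(=O)C=C(C)[C@@H]2[C@@]3(C)[C@@H]1O | target

## Step count and least certain steps

Total: 21 steps. Longest linear sequence: 20 steps (1 to 28 through steps 1 to 17 and 19 to 21); step 18 is a one-step branch from 24; 8, 10 and 24 are bought.

Step 9 (key step). Most likely failure: the carbanion closes onto C1 through a boat (bicyclo[2.2.1] ring), or epoxide isomerisation and proton transfer win because closure to the strained four-membered ring is slow; poor facial choice at C10 is a lesser risk. Fallback, from 11 back to 13, which leaves only C11 electrophilic: dihydroxylation of 11 (OsO4 cat., NMO) from the open face gives cis-diol F1. The C1 hydroxyl, next to a CH2, is silylated selectively (TBSCl, imidazole) to give silyl ether F2, and the hindered C11 hydroxyl is mesylated (MsCl, Et3N) to give mesylate F3. KN(SiMe3)2 then closes ring B by SN2 displacement at C11 to give bicyclic silyl ether F4, and Bu4NF releases 13.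

Step 6. Most likely failure: sluggish cycloaddition of the hindered diene with a β-substituted enone, loss of endo preference against the tert-alkyl group, weak catalyst control over the ring centres relative to C7, or acid damage to the acetonide. Fallback, from 7 back to 9: 7 is combined with crotonimide F5 and Et2AlCl (CH2Cl2, −30 °C). The aluminium-chelated s-cis imide is a much stronger dienophile and its benzyl group covers the Cα-Si face, which should give imide adduct F6. Me(MeO)NH·HCl/AlMe3 then gives Weinreb amide F7, and MeMgBr gives 9.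

Step 7. Most likely failure: enolisation of the hindered ketone towards C4 before TosMIC adds, which would epimerise the C4/C5 cis relation. Fallback, from 9 back to 11, with no base at a carbonyl next to C4: Cp2TiMe2 (toluene, 65 °C) methylenates the ketone to isopropenyl compound F8. 9-BBN, then NaOH/H2O2, hydroborates the 1,1-disubstituted alkene in preference to the ring alkene and gives primary alcohol F9. Dess–Martin oxidation gives aldehyde F10, and I2 in aqueous NH3 converts it into 11.

Step 13. Most likely failure: ring opening of the cyclobutane from the C9 ketyl, or coupling with the wrong relative configuration (trans diol, or cis diol syn to O7). Fallback, from 17 back to 18, without radicals: both aldehydes are methylenated (Ph3P=CH2, THF, −78 to 0 °C) to give diene F11. Ring-closing metathesis with the second-generation Grubbs catalyst (H2IMes)(PCy3)Cl2Ru=CHPh gives cycloheptene F12, and OsO4 (cat.)/NMO adds from the face opposite the allylic 7-alkoxy group to give 18.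

Step 21. Most likely failure: acylation of O9 as well as, or instead of, O8, or acyl migration between the cis oxygens. Fallback, from 22 to 28, in which O9 is protected by construction: aqueous AcOH removes the acetonide of 22 to give diol F13. DDQ under anhydrous conditions (4 Å sieves) joins the 7-O-(4-methoxybenzyl) ether to the neighbouring 8-OH as arylidene acetal F14, leaving only 9-OH free (the trans-related O7 and O9 cannot be bridged). TBSOTf/2,6-lutidine gives silyl ether F15, and aqueous AcOH cleaves the acetal to 7,8-diol F16. Excess 25 acylates both hydroxyls to give bis-angelate F17, and HF·pyridine gives 28.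

Further compounds
F1 | step 9 | cis-C11,C1-diol of 11 (both hydroxyls trans to the C4 and C5 substituents) | CC1(C)OC[C@@H](O1)C(C)(C)[C@@H]2[C@@H](O)[C@@H](O)C[C@@H](C)[C@@H]2[C@@H](C)C#N
F2 | step 9 | C1 tert-butyldimethylsilyl ether of F1 | CC1(C)OC[C@@H](O1)C(C)(C)[C@@H]2[C@@H](O)[C@@H](O[Si](C)(C)C(C)(C)C)C[C@@H](C)[C@@H]2[C@@H](C)C#N
F3 | step 9 | C11 methanesulfonate of F2 | CC1(C)OC[C@@H](O1)C(C)(C)[C@@H]2[C@@H](OS(C)(=O)=O)[C@@H](O[Si](C)(C)C(C)(C)C)C[C@@H](C)[C@@H]2[C@@H](C)C#N
F4 | step 9 | C1 tert-butyldimethylsilyl ether of 13 | CC1(C)OC[C@@H](O1)C(C)(C)[C@@H]2[C@H]3[C@@H](O[Si](C)(C)C(C)(C)C)C[C@@H](C)[C@@H]2[C@@]3(C)C#N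
F5 | step 6 | (R)-4-benzyl-3-[(E)-but-2-enoyl]oxazolidin-2-one | C/C=C/C(=O)N1[C@H](Cc2ccccc2)COC1=O
F6 | step 6 | N-acyl oxazolidinone Diels–Alder adduct (ring centres as in 9) | CC1(C)OC[C@@H](O1)C(C)(C)[C@@H]2C=CC[C@@H](C)[C@@H]2C(=O)N3[C@H](Cc4ccccc4)COC3=O
F7 | step 6 | N-methoxy-N-methyl amide corresponding to 9 | CC1(C)OC[C@@H](O1)C(C)(C)[C@@H]2C=CC[C@@H](C)[C@@H]2C(=O)N(C)OC
F8 | step 7 | isopropenyl compound from 9 | CC1(C)OC[C@@H](O1)C(C)(C)[C@@H]2C=CC[C@@H](C)[C@@H]2C(C)=C
F9 | step 7 | primary alcohol (C9 carbinol, C10 epimers) | CC1(C)OC[C@@H](O1)C(C)(C)[C@@H]2C=CC[C@@H](C)[C@@H]2C(C)CO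
F10 | step 7 | C9 aldehyde (C10 epimers) | CC1(C)OC[C@@H](O1)C(C)(C)[C@@H]2C=CC[C@@H](C)[C@@H]2C(C)C=O
F11 | step 13 | bis-vinyl compound from 17 | C=C[C@@H](OCc1ccc(OC)cc1)C(C)(C)[C@@H]2[C@H]3[C@@H](O)C[C@@H](C)[C@@H]2[C@@]3(C)C=C
F12 | step 13 | tricyclic C8=C9 cycloheptene | C=1[C@@H](OCc4ccc(OC)cc4)C(C)(C)[C@@H]2[C@H]3[C@@H](O)C[C@@H](C)[C@@H]2[C@@]3(C)C=1
F13 | step 21 | 8,9-dihydroxy enone, 7-O-(4-methoxybenzyl) | O[C@@H]1[C@@H](OCc4ccc(OC)cc4)C(C)(C)[C@@H]2[C@H]3C(=O)C=C(C)[C@@H]2[C@@]3(C)[C@@H]1O
F14 | step 21 | 7,8-O-(4-methoxybenzylidene) acetal, 9-OH free (acetal epimers) | COc1ccc(cc1)C4O[C@@H]5[C@@H](O4)C(C)(C)[C@@H]2[C@H]3C(=O)C=C(C)[C@@H]2[C@@]3(C)[C@@H]5O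
F15 | step 21 | 9-O-tert-butyldimethylsilyl ether of F14 | COc1ccc(cc1)C4O[C@@H]5[C@@H](O4)C(C)(C)[C@@H]2[C@H]3C(=O)C=C(C)[C@@H]2[C@@]3(C)[C@@H]5O[Si](C)(C)C(C)(C)C
F16 | step 21 | 7,8-dihydroxy enone, 9-O-tert-butyldimethylsilyl | O[C@@H]1[C@@H](O)C(C)(C)[C@@H]2[C@H]3C(=O)C=C(C)[C@@H]2[C@@]3(C)[C@@H]1O[Si](C)(C)C(C)(C)C
F17 | step 21 | 7,8-di-O-angeloyl enone, 9-O-tert-butyldimethylsilyl | C/C=C(/C)C(=O)O[C@@H]1[C@@H](OC(=O)/C(C)=C\C)C(C)(C)[C@@H]2[C@H]3C(=O)C=C(C)[C@@H]2[C@@]3(C)[C@@H]1O[Si](C)(C)C(C)(C)C
A1 | alternative 1 | (2E,6E)-5-(tert-butyldimethylsilyloxy)-8-(4-methoxybenzyloxy)-3,7-dimethylocta-2,6-dienoyl chloride | O=C(Cl)/C=C(\C)C[C@H](O[Si](C)(C)C(C)(C)C)/C=C(/COCc1ccc(OC)cc1)C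
A2 | alternative 1 | 4-(tert-butyldimethylsilyloxy)-7-(4-methoxybenzyloxymethyl)-7-methyl-2-methylidenebicyclo[3.1.1]heptan-6-one | O=C1[C@H]2[C@@H](O[Si](C)(C)C(C)(C)C)CC(=C)[C@@H]1[C@@]2(C)COCc1ccc(OC)cc1
A3 | alternative 2 | bridged seven-membered cyclic sulfone (SO2 between C2 and C3), 8,9-acetonide, 7-O-tert-butyldimethylsilyl | CC4(C)O[C@@H]1[C@@H](O[Si](C)(C)C(C)(C)C)C(C)(C)[C@@H]2[C@H]3CCS(=O)(=O)C(C)[C@@H]2[C@@]3(C)[C@@H]1O4
A4 | alternative 2 | protected tricyclic C2=C3 alkene (1-deoxo core) | CC4(C)O[C@@H]1[C@@H](O[Si](C)(C)C(C)(C)C)C(C)(C)[C@@H]2[C@H]3CC=C(C)[C@@H]2[C@@]3(C)[C@@H]1O4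
A5 | alternative 3 | 2-(tert-butyldimethylsilyloxy)-1,4-dimethylcyclopenta-2,4-diene-1-carbonitrile | C[C@]1(C#N)C(O[Si](C)(C)C(C)(C)C)=CC(C)=C1
A6 | alternative 3 | (4S)-2,2-dimethyl-4-[(3E)-2-methyl-4-nitrobut-3-en-2-yl]-1,3-dioxolane | CC1(C)OC[C@@H](O1)C(C)(C)/C=C/[N+](=O)[O-]
A7 | alternative 3 | norbornene adduct (bridgehead silyloxy C1, endo nitro C11, exo chain C5, methyl/cyano bridge C10) | CC1(C)OC[C@@H](O1)C(C)(C)[C@@H]2[C@@H]([N+](=O)[O-])[C@@]3(O[Si](C)(C)C(C)(C)C)C=C(C)[C@@H]2[C@@]3(C)C#N
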